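Follow the partner.

    solid substrate ⇌ dissolved substrate, rate k1*(cs1 - [dissolved substrate]) while solid is left; crystals form when [dissolved substrate] > cs1 (cs1 = 0.81 M, k1 = 0.0050 min⁻¹)
    dissolved substrate + partner → product (k2 = 6.1 × 10⁻⁴ M⁻¹ min⁻¹)
    2 partner → homo dimer (k3 = 5.3 × 10⁻⁴ M⁻¹ min⁻¹)
    solid substrate + protic impurity → quenched substrate (k4 = 5.1 × 10⁻⁴ M⁻¹ min⁻¹)

solid substrate 2.0 M; partner 1.10 equiv; protic impurity 0.400 M; time 40 h

- south: doubling the solubility in step 1, all else as stated
- east: doubling the amount of partner, all else as stated
- north-east: doubling the dissolution coefficient of step 1, all else as stated

- two of one species on the left: rate k times its square, two consumed each time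
- solid substrate is a solid; its amount is given per volume of the solution
- at the start none of the solid substrate is in solution
- run time (flask): 40 h

- product at 40 h, in percent of the solid substrate charged
- the change that raises the amount of product at 40 h, in percent of the solid substrate charged most ("none" if none brings more than 2 percentage points) (south / east / north-east / none)
- amount of product at 40 h, in percent of the solid substrate charged, after south

I counted amounts as fractions of the solid substrate charged. I took the dissolved substrate as saturated at 0.405 after a lag of 3.33 h, and during that lag I let the partner dimerise with no coupling. After the lag, coupling is pseudo-first-order in partner, with constant k′ = 4.94 × 10⁻⁴ min⁻¹. I called 0.233 the break-even partner: the level at which dimerising and coupling use partner equally fast. If b is the partner left after the lag, integration gives product = h·ln(1 + (b/h)(1 − e^(−k′(t−lag)))).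

Partner after the lag, then product:

- Flask as stated: 0.750; 26.6%
- South, with h and k′ doubled: the same b; 41.3%
- East: 1.14; 33.7%
- North-east, with the lag halved: 0.892; 29.8%

Reading down the first column, east doubled the charge but raised the partner after the lag by a factor of 1.52. North-east raised it by a factor of 1.19. South left it alone and moved h instead, so my choice was south. In south, saturation plus product comes to 122% of the charge, more than was charged, so the saturation I assumed for south cannot last to the end and that row reckons high.

The forecast gave 26% for the flask, south as the best change and 39% after south, which is less than my south row, reasoning: “Doubling the solubility roughly doubles the dissolved substrate until the solid runs out”.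

The simulation gave 26.2%, then south with 14 percentage points, against 7 points for east and 3.1 points for north-east, and 40.0% after south.

In the flask as stated, at 4.82 h, dimerising used partner 3.8 times as fast as coupling. At 40.0 h in the same flask, partner stood at 7.67% of its own charge, which is 0.0843 of the substrate charge and below the break-even 0.233, with dissolved substrate at 39.6%. For the same flask read at 3.0 d, the break-even formula gives 31.1%, and the simulation gave 30.9%.

The numbers of this flask were chosen freely; what happens was integrated by code.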